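A base charge of 0.0500 equiv looks small, yet the next run turns on how it goes in: at the start (south) or fed over 10 h (south-east).

common to all: starting material 0.46 M
- Sunday's: partner 0.60 equiv; base 0.034 equiv (fed, over 10 h); protic impurity 0.046 M; run made earlier
- Monday's: partner 0.60 equiv; base 0.075 equiv (fed, over 10 h); protic impurity 0.046 M; run made earlier
- Wednesday's: partner 0.30 equiv; base 0.050 equiv (fed, over 10 h); protic impurity 0.046 M; run made earlier
- south: partner 0.600 equiv; base 0.0500 equiv; protic impurity 0.0460 M; everything together at the start; time 10 h
- south-east: partner 0.600 equiv; base 0.0500 equiv (fed, over 10 h); protic impurity 0.0460 M; time 10 h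

| run | time / h | target / % |
|---|---|---|
| Sunday's | 0.667 | 0.2 |
| Sunday's | 1.00 | 1.1 |
| Sunday's | 1.33 | 1.8 |
| Sunday's | 2.50 | 3.6 |
| Sunday's | 3.00 | 5.3 |
| Sunday's | 5.00 | 13.0 |
| Sunday's | 8.00 | 22.8 |
| Monday's | 0.667 | 0.8 |
| Monday's | 1.00 | 1.2 |
| Monday's | 1.33 | 1.5 |
| Monday's | 2.50 | 1.3 |
| Monday's | 3.00 | 2.1 |
| Monday's | 5.00 | 3.5 |
| Monday's | 8.00 | 11.7 |
| Wednesday's | 0.667 | 0.3 |
| Wednesday's | 2.00 | 1.0 |
| Wednesday's | 4.00 | 1.3 |
| Wednesday's | 6.00 | 1.6 |
| Wednesday's | 8.00 | 0.8 |

(each reading ± 0.5 percentage points)



1. the winner by amount of target, in percent of the starting material charged; "neither" if no more than 2 percentage points parts them (south / south-east / neither)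
2. how much target is there at the end, in percent of the starting material charged: south
3. how much target is there at the end, in percent of the starting material charged: south-east

We count turnovers. We suppose that each turnover of starting material releases one unit of a species that speeds the reaction, and that one unit of base takes it up. The slow pace, our name for the turnover while base takes up that species as fast as it forms, then comes from Wednesday's run, where the reading of 1.3 % at 4.00 h gives 0.00150 M h⁻¹, with a scatter of 0.5 percentage points on that reading. This is less than that run's feed of 0.00230 M h⁻¹, and its target readings show no take-off up to 8.00 h. We assume the pace follows the partner left after the protic impurity has taken its share, 0.0920 M on Wednesday and 0.230 M in both new flasks, so the pace there is 0.00374 M h⁻¹.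

Sunday's feed of 0.00156 M h⁻¹ is well below this pace, and Sunday stood at 13.0 % at 5.00 h. Monday's feed of 0.00345 M h⁻¹ lies just below it, and Monday stood at 3.5 % at that time. South-east's feed of 0.00230 M h⁻¹ is also slower than the pace, so turnover should outrun its base from the start.

On this supposition south has first to work through its whole charge of 0.0230 M. Dividing that by the pace gives 6.15 h, the hold time, our estimate of an induction period, out of the 10 h. So we would keep the feed.

The forecast gives south-east, with 8 % in south and 21 % in south-east, holding that “South gets all the base at once, which is the extreme of fast feeding”.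

The flasks give 7.63 % in south and 22.3 % in south-east, so south-east has more target.

    target ⇌ isomer of the product (K = 2.10, k = 6.80 × 10⁻⁵ s⁻¹)
    starting material + partner → target + by-product (k = 9.50 × 10⁻⁶ L mol⁻¹ s⁻¹)
    base + by-product ⇌ salt, settled at all times (K = 79000 L mol⁻¹)
    starting material + partner + by-product → target + 2 by-product (k = 0.00220 L² mol⁻² s⁻¹)
    partner + protic impurity → quenched reagent (k = 0.00650 L mol⁻¹ s⁻¹)

South at 5.00 h, inside its hold time of 6.15 h, still had 25.2 % of its base free, with 0.0172 M as salt, and at 10.0 h it had 0.0385 % free. The neighbour is south with 1.50 equiv of partner, all other charges held. Its partner net of the protic impurity is 0.644 M, so its slow pace is 0.0105 M h⁻¹ and its hold time 2.20 h, shorter than south's. At 10.0 h that neighbour had base at 0 %, starting material at 1.15 % and target at 43.7 %.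

The runs are calculated with constants of no real substance; scatter was added.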